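A leftover was where I began: at 47 min the east run had 47.6% of its starting material not shown as target, and the question was what that share becomes with more catalyst.

| flask | starting material | reagent | catalyst | time |
|---|---|---|---|---|
| east | 0.500 M | 0.750 M | 0.0150 M |  |
| south-west | 1.50 M | 0.750 M | 0.0150 M |  |
| south | 0.500 M | 0.750 M | 0.0300 M |  |
| north-west | 0.500 M | 0.380 M | 0.0150 M |  |
| south-east | 0.500 M | 0.750 M | 0.0690 M | 47 min |

- east run (time / min: [target] / M): 9.4: 0.071; 19: 0.136; 28: 0.181; 38: 0.228; 47: 0.262
- south-west run (time / min: [target] / M): 9.4: 0.220; 19: 0.437; 28: 0.612; 38: 0.674; 47: 0.650
- south run (time / min: [target] / M): 9.4: 0.136; 19: 0.242; 28: 0.307; 38: 0.351; 47: 0.373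
- north-west run (time / min: [target] / M): 9.4: 0.095; 19: 0.177; 28: 0.238; 38: 0.288; 47: 0.305

(readings scatter by 0.003 M)

- the power of [catalyst] that the first rate follows, about the charge of the east run; measure it at two percent of starting material made into target
- the power of [reagent] that the first rate follows, about the charge of the east run; measure it at two percent of starting material made into target
- target in the south-east run at 47 min, as a share of the starting material charged

- Overall: starting material + reagent -> target, with catalyst as catalyst.
- Constant volume, constant temperature.
- The analysis sees a species whether free or bound.
- An order is taken over about fifteen percent of the charge, up and down.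

I treated the loss of starting material as pseudo-first-order, with a rate constant proportional to catalyst. The logarithm of the leftover, taken positive and divided by catalyst and time, is the catalyst constant; the east run gave 1.05 L mol⁻¹ min⁻¹. The south run, with twice the catalyst, gave 0.972 L mol⁻¹ min⁻¹ at the same time.

For the south-east run this meant 0.0727 min⁻¹, so my first round put 96.7% of the starting material through to target by 47 min. I then put that answer back in. The south-west run's target fell from 44.9% to 43.3% of its starting material between 38 min and 47 min, which I read as decay at 0.00403 min⁻¹. I reckoned target in the south-east run at 47 min to be on average 33.2 min old, so my second round gave 84.6%. I expected formation to outrun decay.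

The forecast stood lower than my figure, at 50%, range 36% to 68%: “Target has passed its maximum by 47 min, giving about 50%, which is uncertain”. For the orders it gave 1 in catalyst, range 0.88 to 1.1, and −0.6 in reagent, range −0.85 to −0.4.

The south-east run gave 83.9% at 47 min; about the charge of the east run, the orders came out at 1.0 in catalyst and −0.57 in reagent.

    catalyst + starting material ⇌ catalyst-substrate complex (2.976 L mol⁻¹ min⁻¹, 1.032 min⁻¹)
    catalyst-substrate complex + reagent → target + catalyst (47.10 L mol⁻¹ min⁻¹)
    target → decomposed product (0.004668 min⁻¹)
    catalyst + reagent ⇌ idle catalyst-reagent complex, settled at all times (2.170 L mol⁻¹)

The south run's rate was 2.0 times the east run's where the same amount of target had been made. With 1.05 L mol⁻¹ min⁻¹, a quarter of the south-east run's charge of starting material was reckoned through by 3.96 min. In the south run the same constant gave a quarter of the charge at 9.11 min, and the target reached it at 8.50 min.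

All runs are calculated for substances that don't exist; scatter was added.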